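**Retrosynthetic overview**
- The dimer is opened at the ester between the central (C3') carboxyl of the unit A isocitrate and the neopentyl C15–OH of unit B. Both halves come from one bicyclic alcohol, unit A by deoxygenation at C15.
- The strategy rests on the hindered C11–O–C2' ether carbon lying β to the C8=C12 exocyclic methylene of ring B, together with the C15 oxygen on quaternary C4 of ring A. This pattern is read as the product of a 2-methyloxirane-initiated, allylsilane-terminated cyclisation of an open-chain allylic isocitrate ether.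
- The ether is made on the acyclic chain (Ag2O alkylation of a (2R,3S)-isocitrate triester from (R)-malic acid). Ring A (C4–C5) and then ring B (C9–C10) close in one Lewis acid cascade.
- The chain comes from geranyl acetate (Sharpless epoxidation sets the oxirane centre), methyl acetoacetate and a silylmethyl nucleophile introduced through a Z-enol triflate.

Key step: step 19

Remark: drimane numbering is used (C11 on C9, C12 the methylene carbon on C8, C15 the oxygen-bearing carbon on C4; primed atoms belong to the isocitrate, C2' the ether carbon, C3' the carbon with the central carboxyl). The SMILES is read as 5α-H, 9α-H, 10β-CH3 in both decalins with the C15 oxygen α (equatorial) in unit B, and oxirane opening is assumed to go with inversion as in known epoxy-polyene cyclisations.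

**Route**

Step 1
Reactants: 1 (R)-malic acid
Product: 2 2-[(4R)-2,2-dimethyl-5-oxo-1,3-dioxolan-4-yl]acetic acid
Conditions: 2,2-dimethoxypropane, PPTS (cat.), rt
Reagents that add atoms: 2,2-dimethoxypropane COC(C)(C)OC
Why: acid-catalysed transketalisation ties the α-hydroxy acid pair into the favoured five-membered dioxolanone, leaving the CH2CO2H free and the stereocentre untouched.

Step 2
Reactants: 2 dioxolanone acid
Product: 3 2-(trimethylsilyl)ethyl 2-[(4R)-2,2-dimethyl-5-oxo-1,3-dioxolan-4-yl]acetate
Conditions: Me3SiCH2CH2OH, DCC, DMAP (cat.), CH2Cl2, 0 °C to rt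
Reagents that add atoms: 2-(trimethylsilyl)ethanol OCC[Si](C)(C)C
Why: Steglich carbodiimide esterification of the only free carboxyl runs under neutral conditions that leave the activated dioxolanone closed.

Step 3
Reactants: 3 silylethyl ester dioxolanone
Product: 4 1-methyl 4-[2-(trimethylsilyl)ethyl] (2R)-2-hydroxybutanedioate
Conditions: MeOH, NaOMe (5 mol %), −10 °C, short; AcOH quench
Reagents that add atoms: methanol CO
Why: the dioxolanone is an acyl ketal whose carbonyl should be attacked by methoxide far faster than the primary silylethyl ester exchanges, and the hemiketal then loses acetone to free the 2-hydroxyl (selective methanolysis of an activated ester).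

Step 4
Reactants: 4 mixed (R)-malate diester; 5 tert-butyl bromoacetate
Product: 7 3-tert-butyl 1-methyl 2-[2-(trimethylsilyl)ethyl] (1R,2S)-1-hydroxypropane-1,2,3-tricarboxylate [(2R,3S)-isocitrate triester], via dilithium malate dianion 6 (not isolated)
Conditions: LiN(SiMe3)2 (2.2 equiv), THF, −78 to −20 °C; then 5, −78 to −20 °C; aq. NH4Cl
Reagents that add atoms: none
Why: Frater–Seebach alkylation, in which the chelated lithium alkoxide-enolate is alkylated anti to the alkoxide-bearing substituent, so the new C3' centre is set S relative to the untouched (R)-carbinol and the three carboxyls end up differentiated.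

Step 5
Reactants: 8 geranyl acetate
Product: 9 (2E,6E)-8-hydroxy-3,7-dimethylocta-2,6-dien-1-yl acetate
Conditions: SeO2 (cat.), tBuOOH, salicylic acid (cat.), CH2Cl2, rt
Reagents that add atoms: tert-butyl hydroperoxide CC(C)(C)OO
Why: SeO2-catalysed allylic hydroxylation (ene reaction then 2,3-sigmatropic shift) is selective for the E-methyl of the electron-rich terminal alkene, the acetate deactivating the other alkene.

Step 6
Reactants: 9 8-hydroxygeranyl acetate
Product: 10 (2E)-5-[(2S,3S)-3-(hydroxymethyl)-3-methyloxiran-2-yl]-3-methylpent-2-en-1-yl acetate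
Conditions: Ti(OiPr)4 (10 mol %), L-(+)-diethyl tartrate (12 mol %), tBuOOH, 4 Å MS, CH2Cl2, −20 °C
Reagents that add atoms: tert-butyl hydroperoxide CC(C)(C)OO
Why: Sharpless asymmetric epoxidation of the E-allylic alcohol with the L-(+)-tartrate titanium catalyst delivers oxygen to one enantioface, setting the (2S,3S)-oxirane whose tertiary C–O bond is carried on to the later oxirane centre, while the isolated alkene is left alone.

Step 7
Reactants: 10 epoxy alcohol acetate
Product: 11 (2R,6E)-2,6-dimethyloct-6-ene-1,2,8-triol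
Conditions: LiAlH4, THF, 0 to 40 °C; Fieser work-up
Reagents that add atoms: none
Why: hydride opens the 2,3-epoxy alcohol at the secondary carbon because the other terminus is quaternary, so the tertiary C–O bond keeps its configuration, and the acetate is reduced off in the same operation.

Step 8
Reactants: 11 triol
Product: 12 (2E)-3-methyl-6-[(4R)-2,2,4-trimethyl-1,3-dioxolan-4-yl]hex-2-en-1-ol
Conditions: 2,2-dimethoxypropane, PPTS (cat.), acetone, rt
Reagents that add atoms: 2,2-dimethoxypropane COC(C)(C)OC
Why: only the 1,2-diol can form a five-membered isopropylidene ketal under thermodynamic control, which leaves the allylic primary hydroxyl free.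

Step 9
Reactants: 12 acetonide alcohol
Product: 13 (4R)-4-[(4E)-6-bromo-4-methylhex-4-en-1-yl]-2,2,4-trimethyl-1,3-dioxolane
Conditions: CBr4, PPh3, CH2Cl2, 0 °C
Reagents that add atoms: carbon tetrabromide BrC(Br)(Br)Br
Why: Appel bromination converts the primary allylic alcohol by SN2 displacement of the oxyphosphonium under near-neutral conditions that keep the acetonide and the E alkene.

Step 10
Reactants: 13 allylic bromide; 14 methyl acetoacetate
Product: 16 methyl (6E)-7-methyl-3-oxo-10-[(4R)-2,2,4-trimethyl-1,3-dioxolan-4-yl]dec-6-enoate, via acetoacetate dianion 15 (not isolated)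
Conditions: NaH, THF, 0 °C; n-BuLi, 0 °C; then 13, 0 °C; aq. NH4Cl
Reagents that add atoms: none
Why: γ-alkylation of the acetoacetate dianion, whose terminal carbanion is the more reactive site and displaces the primary allylic bromide by SN2 without allylic transposition.

Step 11
Reactants: 16 β-keto ester
Product: 18 methyl (2Z,6E)-7-methyl-3-(trifluoromethanesulfonyloxy)-10-[(4R)-2,2,4-trimethyl-1,3-dioxolan-4-yl]deca-2,6-dienoate, via potassium Z-enolate 17 (not isolated)
Conditions: KN(SiMe3)2, THF, −78 °C; PhNTf2, −78 to 0 °C; aq. NH4Cl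
Reagents that add atoms: N-phenylbis(trifluoromethanesulfonimide) O=S(=O)(N(c1ccccc1)S(=O)(=O)C(F)(F)F)C(F)(F)F
Why: the potassium enolate of the β-keto ester is held in the chelated cis form, so O-triflation should give the Z-enol triflate with chain and ester trans, the geometry that later places C11 equatorial.

Step 12
Reactants: 18 Z-enol triflate ester
Product: 19 (2Z,6E)-1-hydroxy-7-methyl-10-[(4R)-2,2,4-trimethyl-1,3-dioxolan-4-yl]deca-2,6-dien-3-yl trifluoromethanesulfonate
Conditions: iBu2AlH (2.3 equiv), CH2Cl2, −78 °C; aq. potassium sodium tartrate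
Reagents that add atoms: none
Why: iBu2AlH reduces the conjugated ester to the allylic alcohol at −78 °C, conditions under which enol triflates, acetonides and the alkene geometry are inert.

Step 13
Reactants: 19 allylic alcohol
Product: 20 (2Z,6E)-1-bromo-7-methyl-10-[(4R)-2,2,4-trimethyl-1,3-dioxolan-4-yl]deca-2,6-dien-3-yl trifluoromethanesulfonate
Conditions: CBr4, PPh3, CH2Cl2, −20 °C
Reagents that add atoms: carbon tetrabromide BrC(Br)(Br)Br
Why: Appel bromination of the primary allylic alcohol, where the electron-poor triflyloxy alkene disfavours ionisation so that direct substitution without transposition is expected.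

Step 14
Reactants: 20 allylic bromide enol triflate; 7 isocitrate triester (in excess, recoverable)
Product: 21 3-tert-butyl 1-methyl 2-[2-(trimethylsilyl)ethyl] (1R,2S)-1-{[(2Z,6E)-7-methyl-3-(trifluoromethanesulfonyloxy)-10-[(4R)-2,2,4-trimethyl-1,3-dioxolan-4-yl]deca-2,6-dien-1-yl]oxy}propane-1,2,3-tricarboxylate
Conditions: Ag2O (3 equiv), 4 Å MS, CH2Cl2, dark, rt
Reagents that add atoms: none
Why: Ag2O-mediated O-alkylation of an α-hydroxy ester, in which silver assists loss of bromide under neutral conditions so that the base-sensitive isocitrate (retro-aldol, lactonisation, C3' epimerisation) and both its centres survive, and the enol triflate stands in for the allylsilane because a silylmethyl-substituted allylic bromide would eliminate to a diene.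

Step 15
Reactants: 21 isocitrate ether acetonide
Product: 22 the corresponding (2Z,6E,11R)-11,12-dihydroxy-7,11-dimethyl-3-(trifluoromethanesulfonyloxy)dodeca-2,6-dien-1-yl ether of the isocitrate triester
Conditions: AcOH/THF/H2O (3:1:1), 35 °C
Reagents that add atoms: none
Why: mild aqueous acetic acid hydrolyses the isopropylidene ketal while tert-butyl and silylethyl esters, the enol triflate and the allylic ether are stable, and it is done before the acid-labile allylsilane exists.

Step 16
Reactants: 22 diol
Product: 23 the (2Z,6E,11R)-11-hydroxy-7,11-dimethyl-12-(p-toluenesulfonyloxy)-3-(trifluoromethanesulfonyloxy)dodeca-2,6-dien-1-yl ether of the isocitrate triester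
Conditions: TsCl, Et3N, Bu2SnO (2 mol %), CH2Cl2, 0 °C to rt
Reagents that add atoms: p-toluenesulfonyl chloride Cc1ccc(cc1)S(=O)(=O)Cl
Why: stannylene-accelerated sulfonylation takes the primary hydroxyl of the 1,2-diol selectively, the tertiary hydroxyl being far too hindered.

Step 17
Reactants: 23 hydroxy tosylate enol triflate; 24 (trimethylsilyl)methylmagnesium chloride
Product: 26 the (2Z,6E,11R)-11-hydroxy-7,11-dimethyl-12-(p-toluenesulfonyloxy)-3-[(trimethylsilyl)methyl]dodeca-2,6-dien-1-yl ether of the isocitrate triester, via (trimethylsilyl)methylzinc chloride 25 (not isolated)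
Conditions: 24, ZnCl2, THF, 0 °C; then 23, Pd(PPh3)4 (5 mol %), THF, rt to 40 °C
Reagents that add atoms: none
Why: Negishi coupling, in which zerovalent palladium inserts into the enol triflate C–O bond with retention of geometry and the silylmethylzinc reagent (no β-hydrogen, tolerant of esters, of the neopentyl-type tosylate and of a hindered hydroxyl) transfers CH2SiMe3 to give the allylsilane with C7 and C11 trans.

Step 18
Reactants: 26 allylsilane hydroxy tosylate
Product: 27 3-tert-butyl 1-methyl 2-[2-(trimethylsilyl)ethyl] (1R,2S)-1-{[(2Z,6E)-7-methyl-10-[(2R)-2-methyloxiran-2-yl]-3-[(trimethylsilyl)methyl]deca-2,6-dien-1-yl]oxy}propane-1,2,3-tricarboxylate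
Conditions: NaH (1.05 equiv), THF, 0 °C
Reagents that add atoms: none
Why: the sodium tertiary alkoxide displaces the adjacent primary tosylate in a fast 3-exo-tet closure that should outrun any attack on the esters, and since the tertiary C–O bond is not broken the (R) configuration is kept.

Step 19
Reactants: 27 (R)-2-methyloxirane allylsilane
Product: 28 3-tert-butyl 1-methyl 2-[2-(trimethylsilyl)ethyl] (1R,2S)-1-{[(4R,5R,9S,10S)-15-hydroxydrim-8(12)-en-11-yl]oxy}propane-1,2,3-tricarboxylate (15-hydroxyalbicanyl isocitrate triester; 4α-CH2OH, 5α-H, 9α-H, 10β-CH3)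
Conditions: MeAlCl2 (4 equiv), CH2Cl2, −78 °C; Et3N/MeOH quench; aq. potassium sodium tartrate
Reagents that add atoms: none
Why: MeAlCl2 binds the oxirane oxygen, the C5=C10 alkene attacks the tertiary oxirane carbon C4 from the side opposite the breaking C4–O bond, the C10 cation is captured by the allylsilane carbon C9, and the β-silyl cation at C8 loses Me3Si so that only the C8=C12 exocyclic alkene can form while the oxirane oxygen stays on C15. The closest known reaction is the Lewis acid epoxy-polyene cyclisation terminated by an allylsilane that gives albicanyl-type decalins, and openings of 2,2-disubstituted oxiranes at the tertiary carbon by a tethered alkene are also documented. Ring A closes through the C4–C5 bond by 6-endo attack of the alkene with the oxirane C–O bond outside the new ring, and ring B closes through the C9–C10 bond by 6-endo attack of the allylsilane, both through chairs. C4 is set by inversion at the (R)-oxirane carbon, C5 and C10 by anti addition across the E alkene (trans fusion), and C9 by the allylsilane geometry, in which C7 and C11 are trans so that C11 becomes equatorial. The step needs one of two chair–chair folds, and the aluminium-bound CH2O arm, larger than methyl, is expected to take the equatorial site on ring A away from the axial C10 methyl, which ties the fixed C4 centre to the decalin drawn (the other fold would give a separable diastereomer). Chemoselectivity should be secured by low temperature and excess Lewis acid to saturate the three esters, by the tertiary oxirane carbon ionising far more readily than the allylic ether carbon (its oxygen sits on an ester-bearing carbon), and by the nearby alkene outpacing the 1,2-hydride shift to the aldehyde (Meinwald rearrangement).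

Step 20
Reactants: 28 15-hydroxyalbicanyl isocitrate triester (one portion)
Product: 29 the C15 O-(pentafluorophenoxy)thiocarbonyl derivative of 28
Conditions: C6F5OC(S)Cl, pyridine, DMAP (cat.), CH2Cl2, 0 °C to rt
Reagents that add atoms: O-pentafluorophenyl chlorothionoformate S=C(Cl)Oc1c(F)c(F)c(F)c(F)c1F
Why: acylation of the only hydroxyl gives the electron-poor aryl thionocarbonate, the derivative best suited to radical deoxygenation of a primary alcohol.

Step 21
Reactants: 29 thionocarbonate
Product: 30 3-tert-butyl 1-methyl 2-[2-(trimethylsilyl)ethyl] (1R,2S)-1-{[(5S,9S,10S)-drim-8(12)-en-11-yl]oxy}propane-1,2,3-tricarboxylate (albicanyl isocitrate triester)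
Conditions: Bu3SnH, AIBN (cat.), toluene, 100 °C
Reagents that add atoms: none
Why: Barton–McCombie deoxygenation, in which the stannyl radical adds to the thiocarbonyl, the primary C15–O bond fragments and the radical is reduced to the C4 methyl (C4 ceasing to be stereogenic), the exocyclic alkene being too remote to trap it.

Step 22
Reactants: 30 albicanyl isocitrate triester
Product: 31 (2S,3R)-2-(2-tert-butoxy-2-oxoethyl)-3-{[(5S,9S,10S)-drim-8(12)-en-11-yl]oxy}-4-methoxy-4-oxobutanoic acid (unit A with free central carboxyl)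
Conditions: Bu4NF, THF, 0 °C; cold 0.1 M HCl work-up
Reagents that add atoms: none
Why: fluoride attacks silicon and the 2-(trimethylsilyl)ethyl ester fragments to ethene and the carboxylate, which frees only the central carboxyl and leaves methyl and tert-butyl esters untouched.

Step 23
Reactants: 31 unit A acid; 28 15-hydroxyalbicanyl isocitrate triester (second portion)
Product: 32 protected dimer, the C15 ester of 28 with acid 31
Conditions: 2-methyl-6-nitrobenzoic anhydride, DMAP, Et3N, CH2Cl2, 0 °C to rt
Reagents that add atoms: none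
Why: Shiina esterification, in which the mixed anhydride passes the acyl group through an acylpyridinium to the only free hydroxyl (neopentyl C15–OH) under mild conditions chosen to limit epimerisation at C3' and β-elimination of the C2' alkoxy group.

Step 24
Reactants: 32 protected dimer
Product: 33 dimer with free central carboxyl on unit B and both tert-butyl esters in place
Conditions: Bu4NF, THF, 0 °C; cold 0.1 M HCl work-up
Reagents that add atoms: none
Why: fluoride-induced fragmentation of the single 2-(trimethylsilyl)ethyl ester, selective over methyl, tert-butyl and the inter-unit ester.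

Step 25
Reactants: 33 dimer mono-acid
Product: 35 target CNP0420141.2, via tris(trimethylsilyl) ester 34 (not isolated)
Conditions: Me3SiOTf, 2,6-lutidine, CH2Cl2, 0 °C; then H2O (pH 4 buffer)
Reagents that add atoms: none
Why: Me3SiOTf silylates the tert-butyl ester carbonyls, which lose isobutene under lutidine buffering to give silyl esters that hydrolyse on work-up, a non-protic cleavage that should leave both exocyclic alkenes unisomerised and the methyl esters and inter-unit ester intact.

**Compound list**
1 | (R)-malic acid | O[C@@H](C(=O)O)CC(=O)O | starting material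
2 | 2-[(4R)-2,2-dimethyl-5-oxo-1,3-dioxolan-4-yl]acetic acid | CC1(C)O[C@H](CC(=O)O)C(=O)O1 | intermediate
3 | 2-(trimethylsilyl)ethyl 2-[(4R)-2,2-dimethyl-5-oxo-1,3-dioxolan-4-yl]acetate | CC1(C)O[C@H](CC(=O)OCC[Si](C)(C)C)C(=O)O1 | intermediate
4 | 1-methyl 4-[2-(trimethylsilyl)ethyl] (2R)-2-hydroxybutanedioate | O[C@@H](C(=O)OC)CC(=O)OCC[Si](C)(C)C | intermediate
5 | tert-butyl bromoacetate | BrCC(=O)OC(C)(C)C | starting material
6 | dilithium malate dianion (alkoxide enolate of 4) | [Li+].[Li+].[O-][C@@H](C(=O)OC)C=C([O-])OCC[Si](C)(C)C | intermediate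
7 | (2R,3S)-isocitrate triester with free 2-OH | O[C@@H](C(=O)OC)[C@H](CC(=O)OC(C)(C)C)C(=O)OCC[Si](C)(C)C | intermediate
8 | geranyl acetate | CC(C)=CCC/C(C)=C/COC(C)=O | starting material
9 | (2E,6E)-8-hydroxy-3,7-dimethylocta-2,6-dien-1-yl acetate | OC/C(C)=C/CC/C(C)=C/COC(C)=O | intermediate
10 | (2E)-5-[(2S,3S)-3-(hydroxymethyl)-3-methyloxiran-2-yl]-3-methylpent-2-en-1-yl acetate | OC[C@]1(C)O[C@H]1CC/C(C)=C/COC(C)=O | intermediate
11 | (2R,6E)-2,6-dimethyloct-6-ene-1,2,8-triol | OC[C@](C)(O)CCC/C(C)=C/CO | intermediate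
12 | (2E)-3-methyl-6-[(4R)-2,2,4-trimethyl-1,3-dioxolan-4-yl]hex-2-en-1-ol | C[C@@]1(CCC/C(C)=C/CO)COC(C)(C)O1 | intermediate
13 | (4R)-4-[(4E)-6-bromo-4-methylhex-4-en-1-yl]-2,2,4-trimethyl-1,3-dioxolane | C[C@@]1(CCC/C(C)=C/CBr)COC(C)(C)O1 | intermediate
14 | methyl acetoacetate | CC(=O)CC(=O)OC | starting material
15 | acetoacetate dianion (sodium lithium salt) | [Na+].[Li+].C=C([O-])C=C([O-])OC | intermediate
16 | methyl (6E)-7-methyl-3-oxo-10-[(4R)-2,2,4-trimethyl-1,3-dioxolan-4-yl]dec-6-enoate | C[C@@]1(CCC/C(C)=C/CCC(=O)CC(=O)OC)COC(C)(C)O1 | intermediate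
17 | potassium Z-enolate of 16 | [K+].C[C@@]1(CCC/C(C)=C/CC/C([O-])=C/C(=O)OC)COC(C)(C)O1 | intermediate
18 | Z-enol triflate ester | C[C@@]1(CCC/C(C)=C/CC/C(OS(=O)(=O)C(F)(F)F)=C/C(=O)OC)COC(C)(C)O1 | intermediate
19 | Z-enol triflate allylic alcohol | C[C@@]1(CCC/C(C)=C/CC/C(OS(=O)(=O)C(F)(F)F)=C/CO)COC(C)(C)O1 | intermediate
20 | Z-enol triflate allylic bromide | C[C@@]1(CCC/C(C)=C/CC/C(OS(=O)(=O)C(F)(F)F)=C/CBr)COC(C)(C)O1 | intermediate
21 | allylic isocitrate ether (acetonide, enol triflate) | C[C@@]1(CCC/C(C)=C/CC/C(OS(=O)(=O)C(F)(F)F)=C/CO[C@@H](C(=O)OC)[C@H](CC(=O)OC(C)(C)C)C(=O)OCC[Si](C)(C)C)COC(C)(C)O1 | intermediate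
22 | (11R)-11,12-diol of the isocitrate ether | OC[C@](C)(O)CCC/C(C)=C/CC/C(OS(=O)(=O)C(F)(F)F)=C/CO[C@@H](C(=O)OC)[C@H](CC(=O)OC(C)(C)C)C(=O)OCC[Si](C)(C)C | intermediate
23 | primary tosylate of 22 | Cc1ccc(cc1)S(=O)(=O)OC[C@](C)(O)CCC/C(C)=C/CC/C(OS(=O)(=O)C(F)(F)F)=C/CO[C@@H](C(=O)OC)[C@H](CC(=O)OC(C)(C)C)C(=O)OCC[Si](C)(C)C | intermediate
24 | (trimethylsilyl)methylmagnesium chloride | C[Si](C)(C)C[Mg]Cl | starting material
25 | (trimethylsilyl)methylzinc chloride | C[Si](C)(C)C[Zn]Cl | intermediate
26 | allylsilane hydroxy tosylate | Cc1ccc(cc1)S(=O)(=O)OC[C@](C)(O)CCC/C(C)=C/CC/C(C[Si](C)(C)C)=C/CO[C@@H](C(=O)OC)[C@H](CC(=O)OC(C)(C)C)C(=O)OCC[Si](C)(C)C | intermediate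
27 | (R)-2-methyloxirane allylsilane cyclisation precursor | C[C@@]1(CCC/C(C)=C/CC/C(C[Si](C)(C)C)=C/CO[C@@H](C(=O)OC)[C@H](CC(=O)OC(C)(C)C)C(=O)OCC[Si](C)(C)C)CO1 | intermediate
28 | 15-hydroxyalbicanyl isocitrate triester (unit B, free C15-OH) | OC[C@]1(C)CCC[C@]2(C)[C@@H](CO[C@@H](C(=O)OC)[C@H](CC(=O)OC(C)(C)C)C(=O)OCC[Si](C)(C)C)C(=C)CC[C@@H]12 | intermediate
29 | C15 O-pentafluorophenyl thionocarbonate of 28 | Fc1c(F)c(F)c(OC(=S)OC[C@]2(C)CCC[C@]3(C)[C@@H](CO[C@@H](C(=O)OC)[C@H](CC(=O)OC(C)(C)C)C(=O)OCC[Si](C)(C)C)C(=C)CC[C@@H]23)c(F)c1F | intermediate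
30 | albicanyl isocitrate triester | C=C1CC[C@H]2C(C)(C)CCC[C@]2(C)[C@H]1CO[C@@H](C(=O)OC)[C@H](CC(=O)OC(C)(C)C)C(=O)OCC[Si](C)(C)C | intermediate
31 | albicanyl isocitrate with free central acid (unit A) | C=C1CC[C@H]2C(C)(C)CCC[C@]2(C)[C@H]1CO[C@@H](C(=O)OC)[C@H](CC(=O)OC(C)(C)C)C(=O)O | intermediate
32 | protected dimer | C=C1CC[C@H]2C(C)(C)CCC[C@]2(C)[C@H]1CO[C@@H](C(=O)OC)[C@H](CC(=O)OC(C)(C)C)C(=O)OC[C@]1(C)CCC[C@]2(C)[C@@H](CO[C@@H](C(=O)OC)[C@H](CC(=O)OC(C)(C)C)C(=O)OCC[Si](C)(C)C)C(=C)CC[C@@H]12 | intermediate
33 | dimer mono-acid (bis tert-butyl ester) | C=C1CC[C@H]2C(C)(C)CCC[C@]2(C)[C@H]1CO[C@@H](C(=O)OC)[C@H](CC(=O)OC(C)(C)C)C(=O)OC[C@]1(C)CCC[C@]2(C)[C@@H](CO[C@@H](C(=O)OC)[C@H](CC(=O)OC(C)(C)C)C(=O)O)C(=C)CC[C@@H]12 | intermediate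
34 | tris(trimethylsilyl) ester of the target | C=C1CC[C@H]2C(C)(C)CCC[C@]2(C)[C@H]1CO[C@@H](C(=O)OC)[C@H](CC(=O)O[Si](C)(C)C)C(=O)OC[C@]1(C)CCC[C@]2(C)[C@@H](CO[C@@H](C(=O)OC)[C@H](CC(=O)O[Si](C)(C)C)C(=O)O[Si](C)(C)C)C(=C)CC[C@@H]12 | intermediate
35 | CNP0420141.2 | C=C1CC[C@H]2C(C)(C)CCC[C@]2(C)[C@H]1CO[C@@H](C(=O)OC)[C@H](CC(=O)O)C(=O)OC[C@]1(C)CCC[C@]2(C)[C@@H](CO[C@@H](C(=O)OC)[C@H](CC(=O)O)C(=O)O)C(=C)CC[C@@H]12 | target

**Step count and risks**

Total step count: 25. Longest linear sequence: 21 steps (geranyl acetate 8 to target 35, through steps 5 to 25).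

Steps most likely to fail:

1. Step 19 (bicyclisation). The two chair–chair folds may be poorly discriminated, because only the size of the aluminium-bound CH2O arm separates them, and hydride shift of the opened oxirane or loss of the silyl-activated allylic ether may compete. Fallback: let alkene geometry rather than conformational bias fix C4, by keeping the Sharpless oxirane as an (E)-trisubstituted 2,3-epoxy ether initiator and removing the extra ring A hydroxyl afterwards. It sets out from epoxy alcohol 10. Silylation (tBuMe2SiCl, imidazole) should give the silyl ether acetate F1, K2CO3/MeOH the allylic alcohol F2, and CBr4/PPh3 the bromide F3. Acetoacetate dianion alkylation would give the keto ester F4, KN(SiMe3)2/PhNTf2 the Z-enol triflate ester F5, iBu2AlH the allylic alcohol F6, and CBr4/PPh3 the bromide F7. Ag2O etherification with 7 would give the isocitrate ether F8, and Pd(PPh3)4 coupling with zinc reagent 25 the epoxy allylsilane F9. MeAlCl2 at −78 °C should then give the 3β-hydroxy 15-silyl ether bicycle F10; here the C3–O bond must lie anti to the forming C4–C5 bond, so the chair is imposed and the E-disposed CH2OSi group is forced equatorial. Thiocarbonyldiimidazole would give the C3 imidazolide F11, Bu3SnH/AIBN the 3-deoxy silyl ether F12, and HF·pyridine returns the route to alcohol 28.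

2. Step 14 (Ag2O etherification). Silver-assisted displacement at the hindered, ester-flanked secondary hydroxyl may be too slow, allowing hydrolysis or allylic transposition of the bromide to take over. Fallback: acid-catalysed imidate alkylation in place of halide displacement. It sets out from allylic alcohol 19, which with Cl3CCN and DBU (cat.) should give the trichloroacetimidate F13. This would be coupled with 7 under CF3SO3H (cat.) in CH2Cl2/cyclohexane at −20 °C, coming back at ether 21.

3. Step 23 (ester union). Acyl transfer to the neopentyl C15 hydroxyl may be slow enough for the amine bases to epimerise C3' or to eliminate the C2' alkoxy group from the activated acyl species. Fallback: base-free thiophilic activation through an isolated thioester. It sets out from acid 31, which with 2,2'-dipyridyl disulfide and PPh3 should give the S-pyridin-2-yl thioester F14. This would be joined to alcohol 28 with AgOSO2CF3 and 2,6-di-tert-butyl-4-methylpyridine in toluene at rt, coming back at protected dimer 32.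

**Further compounds**
F1 | step 19 | (2E)-5-[(2S,3S)-3-{[tert-butyl(dimethyl)silyl]oxymethyl}-3-methyloxiran-2-yl]-3-methylpent-2-en-1-yl acetate | CC(C)(C)[Si](C)(C)OC[C@]1(C)O[C@H]1CC/C(C)=C/COC(C)=O
F2 | step 19 | corresponding allylic alcohol | CC(C)(C)[Si](C)(C)OC[C@]1(C)O[C@H]1CC/C(C)=C/CO
F3 | step 19 | corresponding allylic bromide | CC(C)(C)[Si](C)(C)OC[C@]1(C)O[C@H]1CC/C(C)=C/CBr
F4 | step 19 | epoxy β-keto ester | CC(C)(C)[Si](C)(C)OC[C@]1(C)O[C@H]1CC/C(C)=C/CCC(=O)CC(=O)OC
F5 | step 19 | epoxy Z-enol triflate ester | CC(C)(C)[Si](C)(C)OC[C@]1(C)O[C@H]1CC/C(C)=C/CC/C(OS(=O)(=O)C(F)(F)F)=C/C(=O)OC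
F6 | step 19 | epoxy Z-enol triflate allylic alcohol | CC(C)(C)[Si](C)(C)OC[C@]1(C)O[C@H]1CC/C(C)=C/CC/C(OS(=O)(=O)C(F)(F)F)=C/CO
F7 | step 19 | epoxy Z-enol triflate allylic bromide | CC(C)(C)[Si](C)(C)OC[C@]1(C)O[C@H]1CC/C(C)=C/CC/C(OS(=O)(=O)C(F)(F)F)=C/CBr
F8 | step 19 | epoxy enol triflate isocitrate ether | CC(C)(C)[Si](C)(C)OC[C@]1(C)O[C@H]1CC/C(C)=C/CC/C(OS(=O)(=O)C(F)(F)F)=C/CO[C@@H](C(=O)OC)[C@H](CC(=O)OC(C)(C)C)C(=O)OCC[Si](C)(C)C
F9 | step 19 | trisubstituted epoxy allylsilane isocitrate ether | CC(C)(C)[Si](C)(C)OC[C@]1(C)O[C@H]1CC/C(C)=C/CC/C(C[Si](C)(C)C)=C/CO[C@@H](C(=O)OC)[C@H](CC(=O)OC(C)(C)C)C(=O)OCC[Si](C)(C)C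
F10 | step 19 | 3β-hydroxy-15-(tert-butyldimethylsilyloxy)albicanyl isocitrate triester | CC(C)(C)[Si](C)(C)OC[C@]1(C)[C@@H](O)CC[C@]2(C)[C@@H](CO[C@@H](C(=O)OC)[C@H](CC(=O)OC(C)(C)C)C(=O)OCC[Si](C)(C)C)C(=C)CC[C@@H]12
F11 | step 19 | C3 O-(imidazol-1-ylthiocarbonyl) derivative of F10 | CC(C)(C)[Si](C)(C)OC[C@]1(C)[C@@H](OC(=S)n3ccnc3)CC[C@]2(C)[C@@H](CO[C@@H](C(=O)OC)[C@H](CC(=O)OC(C)(C)C)C(=O)OCC[Si](C)(C)C)C(=C)CC[C@@H]12
F12 | step 19 | 15-(tert-butyldimethylsilyloxy)albicanyl isocitrate triester | CC(C)(C)[Si](C)(C)OC[C@]1(C)CCC[C@]2(C)[C@@H](CO[C@@H](C(=O)OC)[C@H](CC(=O)OC(C)(C)C)C(=O)OCC[Si](C)(C)C)C(=C)CC[C@@H]12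
F13 | step 14 | allylic trichloroacetimidate of 19 | C[C@@]1(CCC/C(C)=C/CC/C(OS(=O)(=O)C(F)(F)F)=C/COC(=N)C(Cl)(Cl)Cl)COC(C)(C)O1
F14 | step 23 | S-pyridin-2-yl thioester of 31 | C=C1CC[C@H]2C(C)(C)CCC[C@]2(C)[C@H]1CO[C@@H](C(=O)OC)[C@H](CC(=O)OC(C)(C)C)C(=O)Sc1ccccn1
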